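**Retrosynthetic overview**

- Target 16 comes from 15 by MOM removal. 15 comes from phenol 12 by forming the O1–C8a bond of the 2H-chromene (C4′–O in isoflavone numbering).
- The strategy rests on ring B: the pyran oxygen sits on C4′, ortho to the methoxyl carbon C5′ and meta to the phenol carbon C2′, while C2′–OH and C5′–OMe are para. This is the pattern left when a nucleophile adds next to the acetal carbon of a 4-methoxyphenol-derived quinone monoacetal and methanol is lost.
- 12 comes from iodophenol 7 by acetylation, Sonogashira coupling with alkynol 9, Lindlar reduction to the Z-alkene and deacetylation.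
- 7 comes from 3-iodochromone 4 and boronic acid 5 by Suzuki coupling and ortho-iodination; 4 comes from acetophenone 1 by enaminone iodocyclisation.
- Ring order: the chromone pyranone ring is formed first (step 3), the dimethylpyran ring last (step 10); both benzene rings are bought.

Key step: step 10

Remark: 14 is drawn as its dienol tautomer and its C8a centre is transient. Partial loss of the MOM group during the acid phase of step 10 would only anticipate step 11.

**Route**

Step 1
Reactants: 1 2,4-dihydroxyacetophenone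
Product: 2 1-[2-hydroxy-4-(methoxymethoxy)phenyl]ethanone
Conditions: MOMCl (1.1 equiv), K2CO3, acetone, 0 °C to rt
Reagents that add atoms: chloromethyl methyl ether, COCCl
Why: Williamson-type O-alkylation (MOM ether formation) should take the more acidic, unhindered 4-OH, because the 2-OH is held in a hydrogen bond to the ketone and stays free for the later chromone closure.

Step 2
Reactants: 2 1-[2-hydroxy-4-(methoxymethoxy)phenyl]ethanone
Product: 3 (E)-3-(dimethylamino)-1-[2-hydroxy-4-(methoxymethoxy)phenyl]prop-2-en-1-one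
Conditions: DMF-DMA, toluene, 90 °C
Reagents that add atoms: N,N-dimethylformamide dimethyl acetal, CN(C)C(OC)OC
Why: Condensation of the methyl ketone with the formamide acetal (enaminone formation) supplies the future C2 of the chromone as an (E)-β-dimethylaminoenone.

Step 3
Reactants: 3 (E)-3-(dimethylamino)-1-[2-hydroxy-4-(methoxymethoxy)phenyl]prop-2-en-1-one
Product: 4 3-iodo-7-(methoxymethoxy)chromen-4-one
Conditions: I2, pyridine, CHCl3, rt
Reagents that add atoms: iodine, II
Why: Iodine attacks the enaminone α-carbon, the phenol oxygen adds to the resulting iminium carbon and dimethylamine is lost (iodocyclisation of o-hydroxyaryl enaminones to 3-iodochromones), with pyridine keeping the medium non-acidic for the MOM ether.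

Step 4
Reactants: 4 3-iodo-7-(methoxymethoxy)chromen-4-one; 5 (2-hydroxy-5-methoxyphenyl)boronic acid
Product: 6 3-(2-hydroxy-5-methoxyphenyl)-7-(methoxymethoxy)chromen-4-one
Conditions: PdCl2(dppf) (5 mol%), Na2CO3, DME/H2O, 80 °C, degassed
Reagents that add atoms: none
Why: Suzuki–Miyaura coupling should form the C3–C1′ bond, since oxidative addition of zerovalent palladium into the C3–I bond of the iodoenone is fast and the carbonate base spares the chromone and the MOM ether.

Step 5
Reactants: 6 3-(2-hydroxy-5-methoxyphenyl)-7-(methoxymethoxy)chromen-4-one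
Product: 7 3-(2-hydroxy-3-iodo-5-methoxyphenyl)-7-(methoxymethoxy)chromen-4-one
Conditions: NIS (1.05 equiv), DMF, 0 °C to rt, dark
Reagents that add atoms: N-iodosuccinimide, O=C1CCC(=O)N1I
Why: Electrophilic aromatic iodination is directed by the free phenol to C3′, the only open position ortho to the hydroxyl (C1′ carries the chromone, the para carbon C5′ the methoxyl), while ring A is deactivated by the chromone carbonyl.

Step 6
Reactants: 7 3-(2-hydroxy-3-iodo-5-methoxyphenyl)-7-(methoxymethoxy)chromen-4-one
Product: 8 2-iodo-4-methoxy-6-[7-(methoxymethoxy)-4-oxochromen-3-yl]phenyl acetate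
Conditions: Ac2O, pyridine, DMAP (cat.), CH2Cl2, 0 °C to rt
Reagents that add atoms: acetic anhydride, CC(=O)OC(C)=O
Why: DMAP-catalysed acylation masks the phenol so that the alkyne introduced next cannot cyclise onto it to a benzofuran.

Step 7
Reactants: 8 2-iodo-4-methoxy-6-[7-(methoxymethoxy)-4-oxochromen-3-yl]phenyl acetate; 9 2-methylbut-3-yn-2-ol
Product: 10 2-(3-hydroxy-3-methylbut-1-ynyl)-4-methoxy-6-[7-(methoxymethoxy)-4-oxochromen-3-yl]phenyl acetate
Conditions: PdCl2(PPh3)2 (3 mol%), CuI (5 mol%), Et3N, THF, rt, degassed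
Reagents that add atoms: none
Why: Sonogashira coupling of the aryl iodide with the terminal alkyne should proceed at room temperature, where the aryl acetate, the MOM ether and the free tertiary alcohol are tolerated.

Step 8
Reactants: 10 2-(3-hydroxy-3-methylbut-1-ynyl)-4-methoxy-6-[7-(methoxymethoxy)-4-oxochromen-3-yl]phenyl acetate
Product: 11 2-[(Z)-3-hydroxy-3-methylbut-1-enyl]-4-methoxy-6-[7-(methoxymethoxy)-4-oxochromen-3-yl]phenyl acetate
Conditions: H2 (1 atm), Pd/CaCO3 poisoned with Pb(OAc)2 (Lindlar catalyst), quinoline, EtOAc, rt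
Reagents that add atoms: none
Why: Lindlar semihydrogenation delivers both hydrogens to the same face of the alkyne on the poisoned palladium surface, so the Z-alkene is set here, while the chromone C2=C3 bond and the aryl acetate should not be reduced.

Step 9
Reactants: 11 2-[(Z)-3-hydroxy-3-methylbut-1-enyl]-4-methoxy-6-[7-(methoxymethoxy)-4-oxochromen-3-yl]phenyl acetate
Product: 12 3-{2-hydroxy-3-[(Z)-3-hydroxy-3-methylbut-1-enyl]-5-methoxyphenyl}-7-(methoxymethoxy)chromen-4-one
Conditions: K2CO3 (0.3 equiv), MeOH, 0 °C; pH 7 phosphate buffer work-up, used promptly without acidic silica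
Reagents that add atoms: none
Why: Base-catalysed transesterification of the aryl acetate with methanol frees the phenol under conditions in which the Z-allylic tertiary alcohol cannot ionise, so cyclodehydration onto the phenol oxygen (the angular chromene) should be avoided.

Step 10
Reactants: 12 3-{2-hydroxy-3-[(Z)-3-hydroxy-3-methylbut-1-enyl]-5-methoxyphenyl}-7-(methoxymethoxy)chromen-4-one
Product: 15 3-(5-hydroxy-8-methoxy-2,2-dimethyl-2H-chromen-6-yl)-7-(methoxymethoxy)chromen-4-one, via quinone monoacetal 13 (not isolated), via dienol oxa-Michael adduct 14 (not isolated)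
Conditions: PhI(OAc)2 (1.1 equiv), dry MeOH, −10 °C until 12 is consumed; then CSA (10 mol%), 0 °C to rt
Reagents that add atoms: methanol, CO (supplies the second acetal methoxyl of 13; either methoxyl may be the one that remains at C8)
Why: Proposed new method: oxidation of the 4-methoxyphenol by trivalent iodine in methanol should give the 4,4-dimethoxycyclohexa-2,5-dienone 13, in which C2′ is the carbonyl and C5′ the acetal carbon, so that C4′ becomes the β-carbon of an enone while the phenol oxygen is tied up as the ketone. The tertiary hydroxyl, held over C4′ by the Z-alkene on C3′, should then add in an acid-assisted intramolecular oxa-Michael reaction (6-endo-trig, the ring holding O, CMe2, the two alkene carbons, C3′ and C4′) to give dienol 14. Acid then ionises the acetal at C5′ and loss of the C4′ proton expels methanol, so the arene returns carrying the new C4′–O bond, the C2′ phenol and one C5′ methoxyl. The closest known reactions are the PhI(OAc)2/MeOH preparation of quinone monoacetals and the conjugate addition of amines, thiols or stabilised carbanions to them followed by acid-induced loss of methanol to 3-substituted 4-methoxyphenols, whereas closure of a 2H-chromene by an alcohol tethered to the α-carbon in the same flask has not been described. No stereocenter survives, as C8a of 14 is flattened on rearomatisation. The selectivity needed is C4′–O closure rather than attack of the phenol oxygen on the allylic carbinol, and it should be secured by adding no acid before the phenol is consumed, by the Z-tether reaching only C4′ through a six-membered transition state (C6′ and the acetal carbon are out of reach), and by the reduced tendency of the dienone-bound allylic alcohol to ionise.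

Step 11
Reactants: 15 3-(5-hydroxy-8-methoxy-2,2-dimethyl-2H-chromen-6-yl)-7-(methoxymethoxy)chromen-4-one
Product: 16 7-hydroxy-3-(5-hydroxy-8-methoxy-2,2-dimethyl-2H-chromen-6-yl)chromen-4-one
Conditions: 3 M aq. HCl, MeOH, 50 °C
Reagents that add atoms: none
Why: Acid-catalysed acetal exchange in methanol (MOM ether cleavage) should free the 7-hydroxyl, and the 2,2-dimethyl-2H-chromene and the chromone tolerate dilute methanolic HCl at this temperature.

**Compound list**

1 | 2,4-dihydroxyacetophenone | CC(=O)c1ccc(O)cc1O | starting material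
2 | 1-[2-hydroxy-4-(methoxymethoxy)phenyl]ethanone | CC(=O)c1ccc(OCOC)cc1O | intermediate
3 | (E)-3-(dimethylamino)-1-[2-hydroxy-4-(methoxymethoxy)phenyl]prop-2-en-1-one | CN(C)/C=C/C(=O)c1ccc(OCOC)cc1O | intermediate
4 | 3-iodo-7-(methoxymethoxy)chromen-4-one | COCOc1ccc2c(c1)occ(I)c2=O | intermediate
5 | (2-hydroxy-5-methoxyphenyl)boronic acid | COc1ccc(O)c(B(O)O)c1 | starting material
6 | 3-(2-hydroxy-5-methoxyphenyl)-7-(methoxymethoxy)chromen-4-one | COCOc1ccc2c(c1)occ(-c1cc(OC)ccc1O)c2=O | intermediate
7 | 3-(2-hydroxy-3-iodo-5-methoxyphenyl)-7-(methoxymethoxy)chromen-4-one | COCOc1ccc2c(c1)occ(-c1cc(OC)cc(I)c1O)c2=O | intermediate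
8 | 2-iodo-4-methoxy-6-[7-(methoxymethoxy)-4-oxochromen-3-yl]phenyl acetate | COCOc1ccc2c(c1)occ(-c1cc(OC)cc(I)c1OC(C)=O)c2=O | intermediate
9 | 2-methylbut-3-yn-2-ol | CC(C)(O)C#C | starting material
10 | 2-(3-hydroxy-3-methylbut-1-ynyl)-4-methoxy-6-[7-(methoxymethoxy)-4-oxochromen-3-yl]phenyl acetate | COCOc1ccc2c(c1)occ(-c1cc(OC)cc(C#CC(C)(C)O)c1OC(C)=O)c2=O | intermediate
11 | 2-[(Z)-3-hydroxy-3-methylbut-1-enyl]-4-methoxy-6-[7-(methoxymethoxy)-4-oxochromen-3-yl]phenyl acetate | COCOc1ccc2c(c1)occ(-c1cc(OC)cc(/C=C\C(C)(C)O)c1OC(C)=O)c2=O | intermediate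
12 | 3-{2-hydroxy-3-[(Z)-3-hydroxy-3-methylbut-1-enyl]-5-methoxyphenyl}-7-(methoxymethoxy)chromen-4-one | COCOc1ccc2c(c1)occ(-c1cc(OC)cc(/C=C\C(C)(C)O)c1O)c2=O | intermediate
13 | 2-[(Z)-3-hydroxy-3-methylbut-1-enyl]-4,4-dimethoxy-6-[7-(methoxymethoxy)-4-oxochromen-3-yl]cyclohexa-2,5-dien-1-one (quinone monoacetal, not isolated) | COCOc1ccc2c(c1)occ(C1=CC(OC)(OC)C=C(/C=C\C(C)(C)O)C1=O)c2=O | intermediate
14 | 3-(5-hydroxy-8,8-dimethoxy-2,2-dimethyl-8,8a-dihydro-2H-chromen-6-yl)-7-(methoxymethoxy)chromen-4-one (dienol form of the oxa-Michael adduct, C8a unassigned and transient, not isolated) | COCOc1ccc2c(c1)occ(C1=CC(OC)(OC)C3OC(C)(C)C=CC3=C1O)c2=O | intermediate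
15 | 3-(5-hydroxy-8-methoxy-2,2-dimethyl-2H-chromen-6-yl)-7-(methoxymethoxy)chromen-4-one | COCOc1ccc2c(c1)occ(-c1cc(OC)c3OC(C)(C)C=Cc3c1O)c2=O | intermediate
16 | 7-hydroxy-3-(5-hydroxy-8-methoxy-2,2-dimethyl-2H-chromen-6-yl)chromen-4-one | COc1cc(-c2coc3cc(O)ccc3c2=O)c(O)c2c1OC(C)(C)C=C2 | target

**Step count**

Total: 11 steps. Longest linear sequence: 11 steps (1 to 16).

**Steps most likely to fail**

1. Step 10. Addition of the hindered tertiary hydroxyl to C4′ of the monoacetal may be slower than hydrolysis of the acetal to the quinone or ionisation of the allylic alcohol, or the adduct may revert instead of losing methanol. The fallback uses known chemistry and a different bond construction: the C4′ oxygen is carried in with ring B and the pyran is closed by an aryl propargyl ether Claisen rearrangement. It sets out from 4 and comes back at 16.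
   - Commercial 2-bromo-5-hydroxy-4-methoxybenzaldehyde F1 would be O-alkylated with 3-chloro-3-methylbut-1-yne (K2CO3, KI, cat. CuI, acetone) to 2-bromo-4-methoxy-5-[(2-methylbut-3-yn-2-yl)oxy]benzaldehyde F2.
   - Baeyer–Villiger oxidation (mCPBA, CH2Cl2) would give 2-bromo-4-methoxy-5-[(2-methylbut-3-yn-2-yl)oxy]phenyl formate F3, and methanolysis (K2CO3, MeOH) would give 2-bromo-4-methoxy-5-[(2-methylbut-3-yn-2-yl)oxy]phenol F4.
   - MOMCl and iPr2NEt would give 1-bromo-5-methoxy-2-(methoxymethoxy)-4-[(2-methylbut-3-yn-2-yl)oxy]benzene F5.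
   - Heating in N,N-diethylaniline (about 180 °C) should cause Claisen rearrangement to the only free ortho position, hydrogen shift and oxa-6π closure, giving 6-bromo-8-methoxy-5-(methoxymethoxy)-2,2-dimethyl-2H-chromene F6.
   - Bromine–lithium exchange (nBuLi, THF, −78 °C) and trapping with 2-isopropoxy-4,4,5,5-tetramethyl-1,3,2-dioxaborolane would give 2-[8-methoxy-5-(methoxymethoxy)-2,2-dimethyl-2H-chromen-6-yl]-4,4,5,5-tetramethyl-1,3,2-dioxaborolane F7.
   - Suzuki coupling of F7 with 4 (PdCl2(dppf), K3PO4, dioxane/H2O) would give 3-[8-methoxy-5-(methoxymethoxy)-2,2-dimethyl-2H-chromen-6-yl]-7-(methoxymethoxy)chromen-4-one F8, and both MOM groups would be removed with HCl in MeOH to reach 16.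

2. Step 4. Protodeboronation of the free, electron-rich ortho-hydroxyarylboronic acid may outpace transmetalation. The fallback couples a protected partner and unmasks the phenol by hydrogenolysis. It sets out from 4 and comes back at 6.
   - Commercial 2-bromo-4-methoxyphenol F9 would be benzylated (BnBr, K2CO3, DMF) to 1-(benzyloxy)-2-bromo-4-methoxybenzene F10.
   - Bromine–lithium exchange (nBuLi, THF, −78 °C), B(OiPr)3 and aqueous acid would give [2-(benzyloxy)-5-methoxyphenyl]boronic acid F11.
   - Suzuki coupling with 4 (Pd(PPh3)4, Na2CO3, DME/H2O) would give 3-[2-(benzyloxy)-5-methoxyphenyl]-7-(methoxymethoxy)chromen-4-one F12.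
   - Hydrogenolysis (H2, Pd/C, EtOAc, rt) would deliver 6.

3. Step 8. The semihydrogenation may run on to the saturated side chain, stall, or isomerise the Z-alkene on the catalyst. The fallback brings the Z-alkene in ready-made by cross-coupling, so it also bypasses step 7. It sets out from 8 (with 9) and comes back at 11.
   - Miyaura borylation of 8 (B2pin2, PdCl2(dppf), KOAc, dioxane, 80 °C) would give 4-methoxy-2-[7-(methoxymethoxy)-4-oxochromen-3-yl]-6-(4,4,5,5-tetramethyl-1,3,2-dioxaborolan-2-yl)phenyl acetate F13.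
   - Alkynol 9 would be iodinated (NIS, cat. AgNO3, acetone) to 4-iodo-2-methylbut-3-yn-2-ol F14 and reduced with diimide (2-nitrobenzenesulfonyl hydrazide, Et3N) to (Z)-4-iodo-2-methylbut-3-en-2-ol F15.
   - Suzuki coupling of F13 with F15 (Pd(PPh3)4, K3PO4, THF/H2O, rt) should retain the alkene geometry and give 11. If the acetate is lost under the basic coupling, 12 results directly.

**Further compounds**

F1 | step 10 | 2-bromo-5-hydroxy-4-methoxybenzaldehyde | COc1cc(Br)c(C=O)cc1O
F2 | step 10 | 2-bromo-4-methoxy-5-[(2-methylbut-3-yn-2-yl)oxy]benzaldehyde | COc1cc(Br)c(C=O)cc1OC(C)(C)C#C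
F3 | step 10 | 2-bromo-4-methoxy-5-[(2-methylbut-3-yn-2-yl)oxy]phenyl formate | COc1cc(Br)c(OC=O)cc1OC(C)(C)C#C
F4 | step 10 | 2-bromo-4-methoxy-5-[(2-methylbut-3-yn-2-yl)oxy]phenol | COc1cc(Br)c(O)cc1OC(C)(C)C#C
F5 | step 10 | 1-bromo-5-methoxy-2-(methoxymethoxy)-4-[(2-methylbut-3-yn-2-yl)oxy]benzene | COCOc1cc(OC(C)(C)C#C)c(OC)cc1Br
F6 | step 10 | 6-bromo-8-methoxy-5-(methoxymethoxy)-2,2-dimethyl-2H-chromene | COCOc1c(Br)cc(OC)c2OC(C)(C)C=Cc12
F7 | step 10 | 2-[8-methoxy-5-(methoxymethoxy)-2,2-dimethyl-2H-chromen-6-yl]-4,4,5,5-tetramethyl-1,3,2-dioxaborolane | COCOc1c(B3OC(C)(C)C(C)(C)O3)cc(OC)c2OC(C)(C)C=Cc12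
F8 | step 10 | 3-[8-methoxy-5-(methoxymethoxy)-2,2-dimethyl-2H-chromen-6-yl]-7-(methoxymethoxy)chromen-4-one | COCOc1ccc2c(c1)occ(-c1cc(OC)c3OC(C)(C)C=Cc3c1OCOC)c2=O
F9 | step 4 | 2-bromo-4-methoxyphenol | COc1ccc(O)c(Br)c1
F10 | step 4 | 1-(benzyloxy)-2-bromo-4-methoxybenzene | COc1ccc(OCc2ccccc2)c(Br)c1
F11 | step 4 | [2-(benzyloxy)-5-methoxyphenyl]boronic acid | COc1ccc(OCc2ccccc2)c(B(O)O)c1
F12 | step 4 | 3-[2-(benzyloxy)-5-methoxyphenyl]-7-(methoxymethoxy)chromen-4-one | COCOc1ccc2c(c1)occ(-c1cc(OC)ccc1OCc1ccccc1)c2=O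
F13 | step 8 | 4-methoxy-2-[7-(methoxymethoxy)-4-oxochromen-3-yl]-6-(4,4,5,5-tetramethyl-1,3,2-dioxaborolan-2-yl)phenyl acetate | COCOc1ccc2c(c1)occ(-c1cc(OC)cc(B3OC(C)(C)C(C)(C)O3)c1OC(C)=O)c2=O
F14 | step 8 | 4-iodo-2-methylbut-3-yn-2-ol | CC(C)(O)C#CI
F15 | step 8 | (Z)-4-iodo-2-methylbut-3-en-2-ol | CC(C)(O)/C=C\I
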